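**Retrosynthetic overview**
1. Target 15 ⇒ hydroquinone monomethyl ether 14 (oxidised in the same flask) ⇒ three-component Dötz benzannulation of alkenyl(methoxy)carbene complex 13, acetylene and one CO ligand. With the quinone ring numbered C1(=O), C2(furyl), C3-H, C4(=O), C5-H, C6-H, this closes C4–C5, C6–C1 and C1–C2.
2. Enabling feature: the quinone is a para-dioxygenated six-membered ring. C4 can be a methoxycarbene carbon and C1 an inserted CO, the unsubstituted C5=C6 edge is an acetylene unit, and the C2(furyl)=C3 edge is the alkene of a carbene complex reachable from a furan-2-carbaldehyde.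
3. 13 ⇒ aldehyde 9 + Fischer carbene 12 (aldol condensation makes C2=C3); 12 ⇒ Cr(CO)6 10.
4. 9 ⇒ (S)-alcohol 6 + 3-methylbut-2-enoic acid 7; 6 ⇒ Keck allylation and cross-metathesis on aldehyde 4; 4 ⇒ 4-bromofuran-2-carbaldehyde 1.
5. Ring order: the furan is bought with 1; the quinone ring is the only ring formed and it is formed last.

Key step: step 9

Remark: the stereocentre of the target is read as (S) (O > furyl C > CH2 > H); in the SMILES of the chromium complexes each carbonyl ligand is written Cr=C=O.

**Route**

Step 1
Reactants: 1 4-bromofuran-2-carbaldehyde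
Product: 2 2-(4-bromofuran-2-yl)-1,3-dioxolane
Conditions: HOCH2CH2OH, p-TsOH·H2O (cat.), toluene, reflux, Dean–Stark
Reagents that add atoms: ethylene glycol, OCCO
Why: Acid-catalysed acetalisation with azeotropic removal of water masks the aldehyde as a dioxolane that is inert to the organolithium chemistry of step 2.

Step 2
Reactants: 2 2-(4-bromofuran-2-yl)-1,3-dioxolane
Product: 4 5-(1,3-dioxolan-2-yl)furan-3-carbaldehyde, via furan-3-yllithium 3 (not isolated)
Conditions: n-BuLi, Et2O, −78 °C; DMF, −78 to 0 °C; then H2O
Reagents that add atoms: N,N-dimethylformamide, CN(C)C=O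
Why: Bromine–lithium exchange at −78 °C is faster than any attack on the acetal, the lithiofuran 3 is kept cold so that it does not equilibrate to the α-lithio isomer, and Bouveault-type formylation with DMF places the aldehyde on the former C–Br carbon.

Step 3
Reactants: 4 5-(1,3-dioxolan-2-yl)furan-3-carbaldehyde
Product: 5 (1S)-1-[5-(1,3-dioxolan-2-yl)furan-3-yl]but-3-en-1-ol
Conditions: allylSnBu3, (S)-BINOL (20 mol%), Ti(OiPr)4 (10 mol%), 4 Å MS, CH2Cl2, −20 °C; then aq. NaHCO3
Reagents that add atoms: allyltributylstannane, C=CC[Sn](CCCC)(CCCC)CCCC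
Why: Keck asymmetric allylation, in which the chiral Lewis acid from (S)-BINOL and Ti(OiPr)4 activates the aldehyde and exposes its Si face to the allylstannane, so that the (S) carbinol centre is set by catalyst control as with other aryl aldehydes.

Step 4
Reactants: 5 (1S)-1-[5-(1,3-dioxolan-2-yl)furan-3-yl]but-3-en-1-ol
Product: 6 (1S)-1-[5-(1,3-dioxolan-2-yl)furan-3-yl]-4-methylpent-3-en-1-ol
Conditions: second-generation Grubbs catalyst (5 mol%), 2-methyl-2-butene (large excess), CH2Cl2, 40 °C
Reagents that add atoms: 2-methyl-2-butene, CC=C(C)C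
Why: Olefin cross-metathesis with excess 2-methyl-2-butene exchanges the CH2 terminus for an isopropylidene group, is driven by loss of propene, tolerates the free hydroxyl, furan and acetal, and does not touch the stereocentre.

Step 5
Reactants: 6 (1S)-1-[5-(1,3-dioxolan-2-yl)furan-3-yl]-4-methylpent-3-en-1-ol; 7 3-methylbut-2-enoic acid
Product: 8 (1S)-1-[5-(1,3-dioxolan-2-yl)furan-3-yl]-4-methylpent-3-en-1-yl 3-methylbut-2-enoate
Conditions: DCC, DMAP (cat.), CH2Cl2, 0 °C to rt
Reagents that add atoms: none
Why: Steglich esterification acylates the secondary alcohol through the O-acylisourea and acylpyridinium without breaking the C–O bond at the stereocentre, so the (S) configuration is retained, and the free acid avoids the deconjugation that the acid chloride suffers through a vinylketene.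

Step 6
Reactants: 8 (1S)-1-[5-(1,3-dioxolan-2-yl)furan-3-yl]-4-methylpent-3-en-1-yl 3-methylbut-2-enoate
Product: 9 (1S)-1-(5-formylfuran-3-yl)-4-methylpent-3-en-1-yl 3-methylbut-2-enoate
Conditions: 1 M aq. HCl (cat.), THF, 0 °C to rt
Reagents that add atoms: water, O
Why: Acetal hydrolysis of a furan-2-carbaldehyde dioxolane is fast in dilute aqueous acid, conditions under which the secondary ester, the trisubstituted alkenes and the stereocentre (a furan-3-yl carbinyl ester that ionises only reluctantly) should persist.

Step 7
Reactants: 10 chromium hexacarbonyl Cr(CO)6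
Product: 12 pentacarbonyl(1-methoxyethylidene)chromium, via lithium acetylpentacarbonylchromate 11 (not isolated)
Conditions: MeLi, Et2O, 0 °C to rt; then Me3OBF4, CH2Cl2/H2O, 0 °C
Reagents that add atoms: methyllithium, [Li]C; trimethyloxonium tetrafluoroborate, C[O+](C)C.F[B-](F)(F)F
Why: Fischer carbene synthesis, in which MeLi adds to a CO ligand of Cr(CO)6 to give the acyl chromate 11 and the hard oxonium salt methylates it on oxygen.

Step 8
Reactants: 9 (1S)-1-(5-formylfuran-3-yl)-4-methylpent-3-en-1-yl 3-methylbut-2-enoate; 12 pentacarbonyl(1-methoxyethylidene)chromium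
Product: 13 pentacarbonyl[(2E)-1-methoxy-3-{4-[(1S)-4-methyl-1-(3-methylbut-2-enoyloxy)pent-3-en-1-yl]furan-2-yl}prop-2-en-1-ylidene]chromium
Conditions: Et3N, Me3SiCl, Et2O, rt, dark
Reagents that add atoms: none
Why: Aldol condensation of a Fischer carbene complex, in which the α-hydrogens of 12 are acidic enough for Et3N, Me3SiCl traps the aldolate and promotes elimination, aldehyde 9 cannot enolise, and conjugation with the furan makes the (E)-alkene the expected product.

Step 9
Reactants: 13 pentacarbonyl[(2E)-1-methoxy-3-{4-[(1S)-4-methyl-1-(3-methylbut-2-enoyloxy)pent-3-en-1-yl]furan-2-yl}prop-2-en-1-ylidene]chromium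
Product: 15 (1S)-1-[5-(3,6-dioxocyclohexa-1,4-dien-1-yl)furan-3-yl]-4-methylpent-3-en-1-yl 3-methylbut-2-enoate, via hydroquinone monomethyl ether 14 (not isolated)
Conditions: HC≡CH (about 3 equiv, slow feed as a dilute THF solution), THF, 50 °C, Ar; then (NH4)2Ce(NO3)6, MeCN/H2O, 0 °C
Reagents that add atoms: acetylene, C#C; water, O
Why: Thermal loss of one CO from 13 lets acetylene coordinate and insert into the Cr=C bond (carbene carbon–alkyne carbon), CO then inserts into the η3-vinylcarbene to give an η4-dienylketene (alkyne carbon–CO), and the ketene carbon closes onto the furyl-bearing alkene carbon (CO–alkene carbon) before tautomerisation to the chromium-bound 4-methoxyphenol 14. The closest known reaction type is the Dötz benzannulation of β-aryl alkenyl(methoxy)carbene chromium complexes with terminal alkynes followed by oxidative work-up with tetravalent cerium, which converts the 4-methoxyphenol into the quinone with loss of methanol and takes the new carbonyl oxygen from water. The six-membered carbocycle is closed by a 6π-electrocyclisation of the metal-bound dienylketene, in a formal [3+2+1] union of alkenylcarbene, alkyne and CO. No stereocentre is formed, and the remote (S) centre is neither enolisable nor ionisable under the neutral thermal conditions and should be carried through unchanged. The step needs benzannulation in preference to cyclopentannulation and to uptake of a second alkyne, and alkyne selectivity over the two trisubstituted alkenes and the furan: an alkenyl (not aryl) methoxycarbene on chromium in THF favours CO insertion, slow feeding keeps the acetylene concentration low, the trisubstituted alkenes are too hindered to compete, and symmetric acetylene raises no regiochemical question. In the oxidation the electron-rich 4-methoxyphenol should be consumed much faster than the 2,4-disubstituted furan, which is then deactivated by the quinone.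

**Compound list**
1 | 4-bromofuran-2-carbaldehyde | O=Cc1cc(Br)co1 | starting material
2 | 2-(4-bromofuran-2-yl)-1,3-dioxolane | Brc1coc(C2OCCO2)c1 | intermediate
3 | [5-(1,3-dioxolan-2-yl)furan-3-yl]lithium | [Li]c1coc(C2OCCO2)c1 | intermediate
4 | 5-(1,3-dioxolan-2-yl)furan-3-carbaldehyde | O=Cc1coc(C2OCCO2)c1 | intermediate
5 | (1S)-1-[5-(1,3-dioxolan-2-yl)furan-3-yl]but-3-en-1-ol | C=CC[C@H](O)c1coc(C2OCCO2)c1 | intermediate
6 | (1S)-1-[5-(1,3-dioxolan-2-yl)furan-3-yl]-4-methylpent-3-en-1-ol | CC(C)=CC[C@H](O)c1coc(C2OCCO2)c1 | intermediate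
7 | 3-methylbut-2-enoic acid | CC(C)=CC(=O)O | starting material
8 | (1S)-1-[5-(1,3-dioxolan-2-yl)furan-3-yl]-4-methylpent-3-en-1-yl 3-methylbut-2-enoate | CC(C)=CC[C@H](OC(=O)C=C(C)C)c1coc(C2OCCO2)c1 | intermediate
9 | (1S)-1-(5-formylfuran-3-yl)-4-methylpent-3-en-1-yl 3-methylbut-2-enoate | CC(C)=CC[C@H](OC(=O)C=C(C)C)c1coc(C=O)c1 | intermediate
10 | chromium hexacarbonyl Cr(CO)6 | O=C=[Cr](=C=O)(=C=O)(=C=O)(=C=O)=C=O | starting material
11 | lithium acetylpentacarbonylchromate Li[(OC)5CrC(O)CH3] | CC([O-])=[Cr](=C=O)(=C=O)(=C=O)(=C=O)=C=O.[Li+] | intermediate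
12 | pentacarbonyl(1-methoxyethylidene)chromium (OC)5Cr=C(OMe)CH3 | COC(C)=[Cr](=C=O)(=C=O)(=C=O)(=C=O)=C=O | intermediate
13 | pentacarbonyl[(2E)-1-methoxy-3-{4-[(1S)-4-methyl-1-(3-methylbut-2-enoyloxy)pent-3-en-1-yl]furan-2-yl}prop-2-en-1-ylidene]chromium | CC(C)=CC[C@H](OC(=O)C=C(C)C)c1coc(/C=C/C(OC)=[Cr](=C=O)(=C=O)(=C=O)(=C=O)=C=O)c1 | intermediate
14 | (1S)-1-[5-(2-hydroxy-5-methoxyphenyl)furan-3-yl]-4-methylpent-3-en-1-yl 3-methylbut-2-enoate (formed as its Cr(CO)3 complex) | CC(C)=CC[C@H](OC(=O)C=C(C)C)c1coc(-c2cc(OC)ccc2O)c1 | intermediate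
15 | (1S)-1-[5-(3,6-dioxocyclohexa-1,4-dien-1-yl)furan-3-yl]-4-methylpent-3-en-1-yl 3-methylbut-2-enoate | CC(C)=CC[C@H](OC(=O)C=C(C)C)c1coc(C2=CC(=O)C=CC2=O)c1 | target

**Step count**
Total steps: 9. Longest linear sequence: 8 steps (1 → 2 → 4 → 5 → 6 → 8 → 9 → 13 → 15); step 7 is a one-step side branch.

**Steps most likely to fail**

Step 9. Acetylene may oligomerise at the carbene centre, or a second alkyne may be taken up before CO insertion, which would divert material from the phenol; the furan may also be partly opened oxidatively during the cerium work-up. The fallback replaces acetylene by a silyl-masked alkyne and stages the oxidation. It sets out from 13. Benzannulation with ethynyltrimethylsilane (THF, 50 °C), a monosubstituted alkyne that should insert once and place silicon next to the CO-derived carbon, should give after air decomplexation the silylphenol (1S)-1-{5-[2-hydroxy-5-methoxy-3-(trimethylsilyl)phenyl]furan-3-yl}-4-methylpent-3-en-1-yl 3-methylbut-2-enoate F1. Ipso-protodesilylation of this electron-rich ortho-silylphenol (CF3CO2H, CH2Cl2, 0 °C, short contact) would give the free phenol, and the fallback comes back to the route at 14. Phenol 14 is then isolated and oxidised with (NH4)2Ce(NO3)6 as in the second half of step 9.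

Step 8. The deprotonated complex 12 may add in conjugate fashion to the newly formed alkenyl carbene, and a slow condensation may let both complexes decompose. The fallback introduces the metal last onto a preformed acyl unit. It sets out from 9. Doebner–Knoevenagel condensation with malonic acid (pyridine, cat. piperidine, 80 °C) should give (2E)-3-{4-[(1S)-4-methyl-1-(3-methylbut-2-enoyloxy)pent-3-en-1-yl]furan-2-yl}prop-2-enoic acid F2. Oxalyl chloride with cat. DMF (CH2Cl2, 0 °C) should give the acid chloride (2E)-3-{4-[(1S)-4-methyl-1-(3-methylbut-2-enoyloxy)pent-3-en-1-yl]furan-2-yl}prop-2-enoyl chloride F3. Dipotassium pentacarbonylchromate K2Cr(CO)5 F4 is made from chromium hexacarbonyl 10 and potassium graphite KC8 in THF. Adding F3 to it at −78 °C should give the potassium acyl chromate K[(OC)5CrC(O)CH=CH-furyl] F5. O-Methylation of F5 with Me3OBF4 comes back to the route at 13.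

Step 3. Facial discrimination may be insufficient because the furan oxygen and the dioxolane compete with BINOL for titanium, which would give alcohol of low enantiomeric purity. The fallback is a racemic addition followed by enzymatic kinetic resolution. It sets out from 4. Allylmagnesium bromide (THF, −78 °C) should give racemic 1-[5-(1,3-dioxolan-2-yl)furan-3-yl]but-3-en-1-ol F6. Candida antarctica lipase B with vinyl acetate (MTBE, 30 °C) should acetylate the (R)-enantiomer, as expected for secondary carbinols with one large aryl and one medium alkyl group, to give (1R)-1-[5-(1,3-dioxolan-2-yl)furan-3-yl]but-3-en-1-yl acetate F7. The unreacted (S)-alcohol is separated by chromatography, and the fallback comes back to the route at 5.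

**Further compounds**
F1 | step 9 | (1S)-1-{5-[2-hydroxy-5-methoxy-3-(trimethylsilyl)phenyl]furan-3-yl}-4-methylpent-3-en-1-yl 3-methylbut-2-enoate | CC(C)=CC[C@H](OC(=O)C=C(C)C)c1coc(-c2cc(OC)cc([Si](C)(C)C)c2O)c1
F2 | step 8 | (2E)-3-{4-[(1S)-4-methyl-1-(3-methylbut-2-enoyloxy)pent-3-en-1-yl]furan-2-yl}prop-2-enoic acid | CC(C)=CC[C@H](OC(=O)C=C(C)C)c1coc(/C=C/C(=O)O)c1
F3 | step 8 | (2E)-3-{4-[(1S)-4-methyl-1-(3-methylbut-2-enoyloxy)pent-3-en-1-yl]furan-2-yl}prop-2-enoyl chloride | CC(C)=CC[C@H](OC(=O)C=C(C)C)c1coc(/C=C/C(=O)Cl)c1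
F4 | step 8 | dipotassium pentacarbonylchromate K2Cr(CO)5 | [K+].[K+].O=C=[Cr-2](=C=O)(=C=O)(=C=O)=C=O
F5 | step 8 | potassium pentacarbonyl[(2E)-3-{4-[(1S)-4-methyl-1-(3-methylbut-2-enoyloxy)pent-3-en-1-yl]furan-2-yl}prop-2-enoyl]chromate | [K+].CC(C)=CC[C@H](OC(=O)C=C(C)C)c1coc(/C=C/C([O-])=[Cr](=C=O)(=C=O)(=C=O)(=C=O)=C=O)c1
F6 | step 3 | racemic 1-[5-(1,3-dioxolan-2-yl)furan-3-yl]but-3-en-1-ol | C=CCC(O)c1coc(C2OCCO2)c1
F7 | step 3 | (1R)-1-[5-(1,3-dioxolan-2-yl)furan-3-yl]but-3-en-1-yl acetate | C=CC[C@@H](OC(C)=O)c1coc(C2OCCO2)c1
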